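**Retrosynthetic overview**
- The strategy rests on the 5,6-dihydro-2H-pyran-2-one ring (ring O, C1(=O), C2=C3, C4, C5; chain numbered from the lactone carbonyl C1 to the methyl C26). It is a crotonate unit C1–C4 attached to an aldehyde carbon C5 through C4–C5 and the ring O–C1 bond. Cutting both bonds gives an open-chain, fully silylated C5–C26 aldehyde and a four-carbon silyl dienolate.
- This ring, the only one, is closed last, together with the C5 stereocentre, by a copper(I)–bisphosphine-catalysed vinylogous aldol–lactonisation.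
- The C5–C26 aldehyde is cut at C10–C11 into a C5–C10 epoxide (C7 and C9 from the syn-chlorodiol statin ester) and a C11–C26 2-lithio-1,3-dithiane (C15 from resolved 1,2-epoxytridecane). C11 is then set by 1,3-syn reduction of the unmasked β-hydroxy ketone.
- The ester of the chlorodiol is reduced and silylated before the coupling, because a dithiane anion would enolise a β-silyloxy ester. The C5 aldehyde is released by selective primary desilylation and oxidation just before the ring closure.

Key step: step 16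

Assumption: (S)-Tol-BINAP is written for the copper catalyst on the assumption that it directs the dienolate to the Si face of an unbranched aldehyde; the sense should be confirmed on a simple β-silyloxy aldehyde and the (R)-ligand used if it is the reverse.
Remark: locants C1–C26 are those of the target. Some CIP descriptors change along the route because substituent priorities change; no stereocentre is inverted.

Step 1
Reactants: 1 tert-butyl (3R,5S)-6-chloro-3,5-dihydroxyhexanoate
Product: 2 (3S,5S)-6-chlorohexane-1,3,5-triol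
Conditions: LiBH4, MeOH (additive), THF, 0 °C → rt; aq. work-up
Reagents that add atoms: none
Why: Borohydride reduction of the β-hydroxy ester to the primary alcohol should leave the primary chloride and both carbinol centres (C7, C9) untouched, and it removes the only group that the later dithiane anion would enolise.

Step 2
Reactants: 2 (3S,5S)-6-chlorohexane-1,3,5-triol
Product: 3 (2S,4S)-6-(tert-butyldimethylsilyloxy)-1-chlorohexane-2,4-diol
Conditions: TBSCl (1.05 equiv), imidazole, DMF/CH2Cl2, −20 → 0 °C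
Reagents that add atoms: tert-butyldimethylsilyl chloride (TBSCl), CC(C)(C)[Si](C)(C)Cl
Why: Silylation under steric control should take the primary C5 hydroxyl well ahead of the two secondary ones.

Step 3
Reactants: 3 (2S,4S)-6-(tert-butyldimethylsilyloxy)-1-chlorohexane-2,4-diol
Product: 4 (2S)-4-(tert-butyldimethylsilyloxy)-1-[(2S)-oxiran-2-yl]butan-2-ol
Conditions: K2CO3, MeOH, 0 °C → rt
Reagents that add atoms: none
Why: Intramolecular Williamson closure (3-exo-tet) of the C9 alkoxide on the C10 chloride forms the terminal epoxide with retention at C9, since only the hydroxyl next to CH2Cl can close a favourable ring; this also distinguishes the two secondary hydroxyls.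

Step 4
Reactants: 4 (2S)-4-(tert-butyldimethylsilyloxy)-1-[(2S)-oxiran-2-yl]butan-2-ol
Product: 5 (2S)-2-[(2S)-2,4-bis(tert-butyldimethylsilyloxy)butyl]oxirane
Conditions: TBSCl, imidazole, DMF, rt
Reagents that add atoms: tert-butyldimethylsilyl chloride (TBSCl), CC(C)(C)[Si](C)(C)Cl
Why: Standard silylation of the remaining C7 hydroxyl under neutral conditions that a terminal epoxide tolerates.

Step 5
Reactants: 6 racemic 1,2-epoxytridecane
Product: 7 (S)-1,2-epoxytridecane
Conditions: (S,S)-(salen)Co(III)OAc (0.5 mol %), H2O (0.55 equiv), minimal THF, 0 °C → rt; chromatography or distillation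
Reagents that add atoms: none
Why: Hydrolytic kinetic resolution, in which the (S,S)-cobalt–salen catalyst is expected to hydrate the (R)-epoxide selectively and leave the (S)-epoxide that carries the C15 configuration.

Step 6
Reactants: 7 (S)-1,2-epoxytridecane; 8 2-(2-bromoethyl)-1,3-dioxolane
Product: 10 (4S)-1-(1,3-dioxolan-2-yl)pentadecan-4-ol, via Grignard reagent 9 (not isolated)
Conditions: 8, Mg, THF, ≤ 25 °C; then CuI (10 mol %), 7, −30 → 0 °C; aq. work-up
Reagents that add atoms: none
Why: Copper-catalysed Grignard opening of the terminal epoxide at its CH2 carbon (SN2) forms the C13–C14 bond without touching the C15 stereocentre.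

Step 7
Reactants: 10 (4S)-1-(1,3-dioxolan-2-yl)pentadecan-4-ol
Product: 11 (4S)-1-(1,3-dithian-2-yl)pentadecan-4-ol
Conditions: HS(CH2)3SH, BF3·OEt2 (cat.), CH2Cl2, −20 → 0 °C
Reagents that add atoms: propane-1,3-dithiol, SCCCS
Why: Lewis-acid transthioacetalisation turns the dioxolane into the thermodynamically favoured 1,3-dithiane, and it is run before silylation so that no silyl ether is exposed to BF3.

Step 8
Reactants: 11 (4S)-1-(1,3-dithian-2-yl)pentadecan-4-ol
Product: 12 tert-butyl{[(4S)-1-(1,3-dithian-2-yl)pentadecan-4-yl]oxy}dimethylsilane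
Conditions: TBSCl, imidazole, DMF, rt
Reagents that add atoms: tert-butyldimethylsilyl chloride (TBSCl), CC(C)(C)[Si](C)(C)Cl
Why: Standard silylation of the C15 hydroxyl, so that the only acidic site left is the dithiane C–H.

Step 9
Reactants: 12 tert-butyl{[(4S)-1-(1,3-dithian-2-yl)pentadecan-4-yl]oxy}dimethylsilane; 5 (2S)-2-[(2S)-2,4-bis(tert-butyldimethylsilyloxy)butyl]oxirane
Product: 14 (2S,4S)-4,6-bis(tert-butyldimethylsilyloxy)-1-{2-[(4S)-4-(tert-butyldimethylsilyloxy)pentadecyl]-1,3-dithian-2-yl}hexan-2-ol, via lithiated dithiane 13 (not isolated)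
Conditions: 12 (1.2 equiv), t-BuLi, THF/HMPA (10:1), −78 °C; then 5, −78 → −30 °C; cold aq. quench
Reagents that add atoms: none
Why: Corey–Seebach umpolung, in which the 2-lithio-1,3-dithiane opens the terminal epoxide at C10 by SN2 to form the C10–C11 bond with C9 unchanged; 5 carries no carbonyl or other acidic site that could quench the anion.

Step 10
Reactants: 14 (2S,4S)-4,6-bis(tert-butyldimethylsilyloxy)-1-{2-[(4S)-4-(tert-butyldimethylsilyloxy)pentadecyl]-1,3-dithian-2-yl}hexan-2-ol
Product: 15 (3S,5S,11S)-1,3,11-tris(tert-butyldimethylsilyloxy)-5-hydroxydocosan-7-one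
Conditions: MeI, CaCO3, MeCN/H2O (9:1), 40 °C
Reagents that add atoms: water, O
Why: S-Methylation activates the dithioacetal for hydrolysis to the C11 ketone, and the carbonate buffer should keep the silyl ethers and the β-hydroxy ketone intact.

Step 11
Reactants: 15 (3S,5S,11S)-1,3,11-tris(tert-butyldimethylsilyloxy)-5-hydroxydocosan-7-one
Product: 17 (3S,5R,7R,11S)-1,3,11-tris(tert-butyldimethylsilyloxy)docosane-5,7-diol, via boron chelate 16 (not isolated)
Conditions: Et2BOMe, THF/MeOH (4:1), −78 °C; NaBH4, −78 °C; AcOH, then repeated evaporation from MeOH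
Reagents that add atoms: none
Why: Narasaka–Prasad reduction, in which the diethylboron chelate of the C9 hydroxyl and C11 carbonyl adopts a half-chair and external hydride adds axially, which sets C11 1,3-syn to C9.

Step 12
Reactants: 17 (3S,5R,7R,11S)-1,3,11-tris(tert-butyldimethylsilyloxy)docosane-5,7-diol
Product: 18 (3S,5R,7R,11S)-1,3,5,7,11-pentakis(tert-butyldimethylsilyloxy)docosane
Conditions: TBSOTf (3 equiv), 2,6-lutidine, CH2Cl2, −78 → 0 °C
Reagents that add atoms: tert-butyldimethylsilyl trifluoromethanesulfonate (TBSOTf), CC(C)(C)[Si](C)(C)OS(=O)(=O)C(F)(F)F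
Why: The silyl triflate is reactive enough to silylate both hindered secondary hydroxyls of the syn-1,3-diol (C9, C11).

Step 13
Reactants: 18 (3S,5R,7R,11S)-1,3,5,7,11-pentakis(tert-butyldimethylsilyloxy)docosane
Product: 19 (3S,5R,7R,11S)-3,5,7,11-tetrakis(tert-butyldimethylsilyloxy)docosan-1-ol
Conditions: HF·pyridine, pyridine, THF, 0 °C, monitored and stopped at full conversion of 18
Reagents that add atoms: none
Why: Selective desilylation under steric control, since buffered HF·pyridine should cleave the unhindered primary C5 silyl ether much faster than the four secondary ones.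

Step 14
Reactants: 19 (3S,5R,7R,11S)-3,5,7,11-tetrakis(tert-butyldimethylsilyloxy)docosan-1-ol
Product: 20 (3R,5R,7R,11S)-3,5,7,11-tetrakis(tert-butyldimethylsilyloxy)docosanal
Conditions: Dess–Martin periodinane, NaHCO3 (solid buffer), CH2Cl2, 0 °C → rt; used without storage
Reagents that add atoms: none
Why: Dess–Martin oxidation gives the C5 aldehyde under near-neutral conditions, which should avoid β-elimination of the C7 silyloxy group.

Step 15
Reactants: 21 methyl (E)-but-2-enoate (methyl crotonate)
Product: 23 1-methoxy-1-(trimethylsilyloxy)buta-1,3-diene, via lithium dienolate 22 (not isolated)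
Conditions: LDA (from n-BuLi, i-Pr2NH), THF/DMPU, −78 °C; TMSCl, −78 °C → rt; distillation
Reagents that add atoms: chlorotrimethylsilane (TMSCl), C[Si](C)(C)Cl
Why: γ-Deprotonation of the crotonate to the extended dienolate (the polar co-solvent suppresses conjugate addition of the amide) followed by O-silylation gives the silyl ketene acetal diene.

Step 16
Reactants: 20 (3R,5R,7R,11S)-3,5,7,11-tetrakis(tert-butyldimethylsilyloxy)docosanal; 23 1-methoxy-1-(trimethylsilyloxy)buta-1,3-diene
Product: 26 (6S)-6-[(2S,4R,6R,10S)-2,4,6,10-tetrakis(tert-butyldimethylsilyloxy)henicosyl]-5,6-dihydro-2H-pyran-2-one, via copper dienolate 24 (not isolated), via copper aldolate 25 (not isolated)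
Conditions: Cu(OTf)2 (10 mol %), (S)-Tol-BINAP (11 mol %), Bu4N[Ph3SiF2] (20 mol %), THF, rt; then 23 (2 equiv) and 20, −20 °C → rt
Reagents that add atoms: none
Why: Fluoride (later methoxide) on copper transmetalates 23 to the chiral bisphosphine–copper(I) dienolate 24, which adds through its γ-carbon C4 to the aldehyde carbon C5 in a closed six-membered transition state that delivers the new C2=C3 bond cis and gives the copper aldolate 25. The C5 alkoxide oxygen then attacks the ester carbonyl C1 in a 6-exo-trig acyl substitution, which closes the only ring (O–C1–C2=C3–C4–C5) and expels copper methoxide; this desilylates the next molecule of 23 and turns the catalyst over, so diene and carbonyl are joined in a formal [4+2] sense. The closest known reaction type is the copper(I)–bisphosphine-catalysed asymmetric vinylogous Mukaiyama aldol–lactonisation of aldehydes with ester-derived silyl dienolates. The C5 stereocentre is set by the ligand: the route needs attack on the Si face of the aldehyde, which places the C5 oxygen syn to the C7 silyloxy group. Because C6 is an unbranched methylene and every other oxygen is a bulky, non-chelating silyl ether, the substrate offers only the weak 1,3-anti preference of a β-silyloxy aldehyde, so the catalyst enantiomer should decide the face even if the pairing is mismatched. γ- rather than α-attack is expected from the metallo-dienolate pathway, and the near-neutral turnover should spare the β-silyloxy aldehyde from elimination.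

Step 17
Reactants: 26 (6S)-6-[(2S,4R,6R,10S)-2,4,6,10-tetrakis(tert-butyldimethylsilyloxy)henicosyl]-5,6-dihydro-2H-pyran-2-one
Product: 27 (6S)-6-[(2R,4R,6R,10S)-2,4,6,10-tetrahydroxyhenicosyl]-5,6-dihydro-2H-pyran-2-one
Conditions: HF·pyridine, pyridine, THF, 0 °C → rt
Reagents that add atoms: none
Why: Global fluoride desilylation under mildly acidic, buffered conditions should free the four secondary hydroxyls while avoiding the base-promoted oxa-Michael addition of the C7 hydroxyl to the enoate.

**Compound list**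
1 | tert-butyl (3R,5S)-6-chloro-3,5-dihydroxyhexanoate | ClC[C@@H](O)C[C@@H](O)CC(=O)OC(C)(C)C | starting material
2 | (3S,5S)-6-chlorohexane-1,3,5-triol | ClC[C@@H](O)C[C@@H](O)CCO | intermediate
3 | (2S,4S)-6-(tert-butyldimethylsilyloxy)-1-chlorohexane-2,4-diol | ClC[C@@H](O)C[C@@H](O)CCO[Si](C)(C)C(C)(C)C | intermediate
4 | (2S)-4-(tert-butyldimethylsilyloxy)-1-[(2S)-oxiran-2-yl]butan-2-ol | C1[C@@H](O1)C[C@@H](O)CCO[Si](C)(C)C(C)(C)C | intermediate
5 | (2S)-2-[(2S)-2,4-bis(tert-butyldimethylsilyloxy)butyl]oxirane (C5–C10 epoxide) | C1[C@@H](O1)C[C@@H](O[Si](C)(C)C(C)(C)C)CCO[Si](C)(C)C(C)(C)C | intermediate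
6 | racemic 1,2-epoxytridecane (2-undecyloxirane) | CCCCCCCCCCCC1CO1 | starting material
7 | (S)-1,2-epoxytridecane | CCCCCCCCCCC[C@H]1CO1 | intermediate
8 | 2-(2-bromoethyl)-1,3-dioxolane | BrCCC1OCCO1 | starting material
9 | [2-(1,3-dioxolan-2-yl)ethyl]magnesium bromide | Br[Mg]CCC1OCCO1 | intermediate
10 | (4S)-1-(1,3-dioxolan-2-yl)pentadecan-4-ol | CCCCCCCCCCC[C@H](O)CCCC1OCCO1 | intermediate
11 | (4S)-1-(1,3-dithian-2-yl)pentadecan-4-ol | CCCCCCCCCCC[C@H](O)CCCC1SCCCS1 | intermediate
12 | tert-butyl{[(4S)-1-(1,3-dithian-2-yl)pentadecan-4-yl]oxy}dimethylsilane (C11–C26 dithiane) | CCCCCCCCCCC[C@H](O[Si](C)(C)C(C)(C)C)CCCC1SCCCS1 | intermediate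
13 | 2-lithio derivative of 12 | CCCCCCCCCCC[C@H](O[Si](C)(C)C(C)(C)C)CCCC1([Li])SCCCS1 | intermediate
14 | (2S,4S)-4,6-bis(tert-butyldimethylsilyloxy)-1-{2-[(4S)-4-(tert-butyldimethylsilyloxy)pentadecyl]-1,3-dithian-2-yl}hexan-2-ol | CCCCCCCCCCC[C@H](O[Si](C)(C)C(C)(C)C)CCCC1(SCCCS1)C[C@@H](O)C[C@@H](O[Si](C)(C)C(C)(C)C)CCO[Si](C)(C)C(C)(C)C | intermediate
15 | (3S,5S,11S)-1,3,11-tris(tert-butyldimethylsilyloxy)-5-hydroxydocosan-7-one | CCCCCCCCCCC[C@H](O[Si](C)(C)C(C)(C)C)CCCC(=O)C[C@@H](O)C[C@@H](O[Si](C)(C)C(C)(C)C)CCO[Si](C)(C)C(C)(C)C | intermediate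
16 | O-diethylboryl derivative (boron chelate) of 15 | CCCCCCCCCCC[C@H](O[Si](C)(C)C(C)(C)C)CCCC(=O)C[C@@H](OB(CC)CC)C[C@@H](O[Si](C)(C)C(C)(C)C)CCO[Si](C)(C)C(C)(C)C | intermediate
17 | (3S,5R,7R,11S)-1,3,11-tris(tert-butyldimethylsilyloxy)docosane-5,7-diol | CCCCCCCCCCC[C@H](O[Si](C)(C)C(C)(C)C)CCC[C@@H](O)C[C@@H](O)C[C@@H](O[Si](C)(C)C(C)(C)C)CCO[Si](C)(C)C(C)(C)C | intermediate
18 | (3S,5R,7R,11S)-1,3,5,7,11-pentakis(tert-butyldimethylsilyloxy)docosane | CCCCCCCCCCC[C@H](O[Si](C)(C)C(C)(C)C)CCC[C@@H](O[Si](C)(C)C(C)(C)C)C[C@@H](O[Si](C)(C)C(C)(C)C)C[C@@H](O[Si](C)(C)C(C)(C)C)CCO[Si](C)(C)C(C)(C)C | intermediate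
19 | (3S,5R,7R,11S)-3,5,7,11-tetrakis(tert-butyldimethylsilyloxy)docosan-1-ol | CCCCCCCCCCC[C@H](O[Si](C)(C)C(C)(C)C)CCC[C@@H](O[Si](C)(C)C(C)(C)C)C[C@@H](O[Si](C)(C)C(C)(C)C)C[C@@H](O[Si](C)(C)C(C)(C)C)CCO | intermediate
20 | (3R,5R,7R,11S)-3,5,7,11-tetrakis(tert-butyldimethylsilyloxy)docosanal (C5–C26 aldehyde) | CCCCCCCCCCC[C@H](O[Si](C)(C)C(C)(C)C)CCC[C@@H](O[Si](C)(C)C(C)(C)C)C[C@@H](O[Si](C)(C)C(C)(C)C)C[C@@H](O[Si](C)(C)C(C)(C)C)CC=O | intermediate
21 | methyl (E)-but-2-enoate (methyl crotonate) | C/C=C/C(=O)OC | starting material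
22 | lithium dienolate of methyl crotonate | C=CC=C(OC)O[Li] | intermediate
23 | 1-methoxy-1-(trimethylsilyloxy)buta-1,3-diene | C=CC=C(OC)O[Si](C)(C)C | intermediate
24 | copper(I) dienolate of methyl crotonate (bisphosphine ligand omitted) | C=CC=C(OC)O[Cu] | intermediate
25 | copper(I) alkoxide of methyl (2Z,5S)-5-hydroxy-7,9,11,15-tetrakis(tert-butyldimethylsilyloxy)hexacos-2-enoate (other centres as in 20; ligand omitted) | CCCCCCCCCCC[C@H](O[Si](C)(C)C(C)(C)C)CCC[C@@H](O[Si](C)(C)C(C)(C)C)C[C@@H](O[Si](C)(C)C(C)(C)C)C[C@@H](O[Si](C)(C)C(C)(C)C)C[C@@H](O[Cu])C/C=C\C(=O)OC | intermediate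
26 | (6S)-6-[(2S,4R,6R,10S)-2,4,6,10-tetrakis(tert-butyldimethylsilyloxy)henicosyl]-5,6-dihydro-2H-pyran-2-one | CCCCCCCCCCC[C@H](O[Si](C)(C)C(C)(C)C)CCC[C@@H](O[Si](C)(C)C(C)(C)C)C[C@@H](O[Si](C)(C)C(C)(C)C)C[C@@H](O[Si](C)(C)C(C)(C)C)C[C@@H]1CC=CC(=O)O1 | intermediate
27 | (6S)-6-[(2R,4R,6R,10S)-2,4,6,10-tetrahydroxyhenicosyl]-5,6-dihydro-2H-pyran-2-one | CCCCCCCCCCC[C@H](O)CCC[C@@H](O)C[C@@H](O)C[C@@H](O)C[C@@H]1CC=CC(=O)O1 | target

**Step count**
Total: 17 steps. Longest linear sequence: 12 steps (steps 1–4, 9–14, 16, 17; the branch through steps 5–8 is equally long).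

**Steps most likely to fail**

Step 16. The risks are poor or reversed facial selectivity at C5 in a possibly mismatched catalyst/substrate pairing, diversion of the aldolate into the open-chain (E)-enoate that cannot lactonise, and β-elimination of the C7 silyloxy group under the basic copper alkoxide. The fallback sets out from aldehyde 20 and comes back at lactone 26, and it builds the ring by metathesis instead. Aldehyde 20 is allylated with (−)-B-allyldiisopinocampheylborane [from (+)-α-pinene; Et2O, −78 °C, then NaOH/H2O2], a reagent-controlled Si-face allylboration that should give the homoallylic alcohol (C5 hydroxyl syn to the C7 silyloxy group) F1. Acryloyl chloride, Et3N and catalytic DMAP in CH2Cl2 at 0 °C then give the acrylate ester F2. Ring-closing metathesis of F2 with the second-generation Grubbs catalyst (CH2Cl2, 40 °C) forms the C2=C3 bond and gives 26.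

Step 9. The risks are slow epoxide opening by the hindered tertiary dithiane anion, with decomposition of the anion competing, and migration of the C7 silyl group to the new C9 alkoxide. The fallback sets out from epoxides 7 and 5 and comes back at hydroxy ketone 15, and it replaces the acyl-anion coupling by an alkynylation followed by directed alkyne oxygenation. Epoxide 7 is opened by 3-lithio-1-(trimethylsilyl)propyne (from 1-(trimethylsilyl)propyne and n-BuLi, THF, −78 → −20 °C) to give (5S)-1-(trimethylsilyl)hexadec-1-yn-5-ol F3. TBSCl/imidazole gives its silyl ether F4, and K2CO3 in MeOH removes the alkynyl silyl group to give the terminal alkyne tert-butyl{[(5S)-hexadec-1-yn-5-yl]oxy}dimethylsilane F5. The lithium acetylide of F5 (n-BuLi, then BF3·OEt2, THF, −78 °C) opens epoxide 5 at C10 to give the homopropargylic alcohol F6. 1,1,3,3-Tetramethyldisilazane converts the C9 hydroxyl into the dimethylsilyl ether F7. A platinum(0)–divinyltetramethyldisiloxane catalyst then effects 5-exo-dig intramolecular hydrosilylation, placing silicon on C11 in the cyclic alkylidene oxasilolane F8. Tamao oxidation (H2O2, KF, KHCO3, THF/MeOH) converts the C11–Si bond into the C11 ketone and gives 15.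

Step 13. The risk is insufficient discrimination between the primary and the four secondary silyl ethers, leading to over-desilylation or incomplete conversion. The fallback sets out from diol 17 and comes back at the target 27. It never makes the penta-silyl ether: the primary silyl ether is removed at the diol stage, where only two secondary silyl ethers compete, by the same acid that installs a cyclic acetal on C9/C11. Camphorsulfonic acid (cat.) in MeOH/CH2Cl2 at 0 °C cleaves the primary silyl ether of 17; 2,2-dimethoxypropane is then added to the same flask to tie the C9 and C11 oxygens as the syn-acetonide (any mixed ketal on the primary hydroxyl is hydrolysed on aqueous work-up), giving the acetonide alcohol F9. Dess–Martin oxidation gives the acetonide aldehyde F10. The conditions of step 16 with dienolate 23 give the acetonide-protected lactone F11. Aqueous HF in MeCN then removes the two silyl ethers and the acetonide and gives 27.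

Further compounds
F1 | step 16 | (4S,6S,8R,10R,14S)-6,8,10,14-tetrakis(tert-butyldimethylsilyloxy)pentacos-1-en-4-ol (C5 homoallylic alcohol) | CCCCCCCCCCC[C@H](O[Si](C)(C)C(C)(C)C)CCC[C@@H](O[Si](C)(C)C(C)(C)C)C[C@@H](O[Si](C)(C)C(C)(C)C)C[C@@H](O[Si](C)(C)C(C)(C)C)C[C@@H](O)CC=C
F2 | step 16 | acrylate ester of F1 | CCCCCCCCCCC[C@H](O[Si](C)(C)C(C)(C)C)CCC[C@@H](O[Si](C)(C)C(C)(C)C)C[C@@H](O[Si](C)(C)C(C)(C)C)C[C@@H](O[Si](C)(C)C(C)(C)C)C[C@@H](OC(=O)C=C)CC=C
F3 | step 9 | (5S)-1-(trimethylsilyl)hexadec-1-yn-5-ol | CCCCCCCCCCC[C@H](O)CCC#C[Si](C)(C)C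
F4 | step 9 | tert-butyldimethylsilyl ether of F3 | CCCCCCCCCCC[C@H](O[Si](C)(C)C(C)(C)C)CCC#C[Si](C)(C)C
F5 | step 9 | tert-butyl{[(5S)-hexadec-1-yn-5-yl]oxy}dimethylsilane | CCCCCCCCCCC[C@H](O[Si](C)(C)C(C)(C)C)CCC#C
F6 | step 9 | C9 homopropargylic alcohol (C11≡C12 alkyne; C5, C7, C15 silyl ethers) | CCCCCCCCCCC[C@H](O[Si](C)(C)C(C)(C)C)CCC#CC[C@@H](O)C[C@@H](O[Si](C)(C)C(C)(C)C)CCO[Si](C)(C)C(C)(C)C
F7 | step 9 | O-dimethylsilyl ether of F6 | CCCCCCCCCCC[C@H](O[Si](C)(C)C(C)(C)C)CCC#CC[C@@H](O[SiH](C)C)C[C@@H](O[Si](C)(C)C(C)(C)C)CCO[Si](C)(C)C(C)(C)C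
F8 | step 9 | 2,2-dimethyl-1,2-oxasilolane with exocyclic C11=C12 alkene (silicon on C11) | CCCCCCCCCCC[C@H](O[Si](C)(C)C(C)(C)C)CC/C=C1\C[C@H](C[C@@H](O[Si](C)(C)C(C)(C)C)CCO[Si](C)(C)C(C)(C)C)O[Si]1(C)C
F9 | step 13 | (3S)-3-(tert-butyldimethylsilyloxy)-4-{(4R,6R)-6-[(4S)-4-(tert-butyldimethylsilyloxy)pentadecyl]-2,2-dimethyl-1,3-dioxan-4-yl}butan-1-ol | CCCCCCCCCCC[C@H](O[Si](C)(C)C(C)(C)C)CCC[C@@H]1C[C@H](C[C@@H](O[Si](C)(C)C(C)(C)C)CCO)OC(C)(C)O1
F10 | step 13 | (3R)-3-(tert-butyldimethylsilyloxy)-4-{(4R,6R)-6-[(4S)-4-(tert-butyldimethylsilyloxy)pentadecyl]-2,2-dimethyl-1,3-dioxan-4-yl}butanal | CCCCCCCCCCC[C@H](O[Si](C)(C)C(C)(C)C)CCC[C@@H]1C[C@H](C[C@@H](O[Si](C)(C)C(C)(C)C)CC=O)OC(C)(C)O1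
F11 | step 13 | (6S)-5,6-dihydro-2H-pyran-2-one with C7 and C15 silyl ethers and C9/C11 acetonide | CCCCCCCCCCC[C@H](O[Si](C)(C)C(C)(C)C)CCC[C@@H]1C[C@H](C[C@@H](O[Si](C)(C)C(C)(C)C)C[C@@H]2CC=CC(=O)O2)OC(C)(C)O1
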